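The route rests on cutting the bond between the arene and C4a, the quaternary carbon common to rings A, B and C. The feature exploited is that C4a is allylic in the target. The ring C double bond C5=C6 starts beside it, and C6 holds the methyl group. Moving that alkene to C4a=C5 and putting acetate on C6 lets an aryl–palladium unit anchored at benzylic C8 add to C4a while acetate departs (syn SN2′). One operation makes the arene–C4a bond, closes five-membered ring B, sets C4a and restores the C5=C6 alkene. The precursor is an 8a-prenyl octalin with a trans, axial 8-aryl group carrying an ortho-boronic acid, a cis C6 acetate and silyl ethers at C1 and C4.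

Key step: step 13

**Notation and design remarks**

- **Numbering (octalin).**
  - Ring A = C1, C2, C3, C4, C4a, C8a.
  - Ring C = C4a, C5, C6, C7, C8, C8a.
  - Ring B = C4a, C8a, C8 plus two arene carbons.
  - Ring D = arene.
- **Faces.** β is the face that carries the prenyl group and α is the opposite face. In this numbering the target is (4aR,8R,8aS): prenyl is β on C8a, and the arene bridge is α on both C8 and C4a.
- **C1 protection.** C1 is carried as an equatorial β silyl ether and not as a ketal.
  - C1 and C8 both hang on C8a, so the axial oxygen of a C1 ketal would be syn-axial to the axial 8α-aryl group and would lie over the arene after ring closure.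
  - With the ether only a hydrogen points there.
  - Both silyl ethers later leave in one step, and both carbinols are oxidised in one step.
- **Boron handle.** It comes from a bromine atom that arrives with the arene, and it is exchanged for boron before any ester is present.
  - The site is flanked on both sides, so C–H borylation or lithiation of the finished acetate would lack regiocontrol.
  - A borylation with zerovalent palladium would ionise the allylic acetate.
- **Aryl introduction.** The aryl group is added to a cross-conjugated dienone.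
  - This makes the trans (axial) aryl/prenyl relationship substrate-controlled.
  - It also lets the absolute configuration come from an established organocatalytic annulation.
- **C4 configuration.** C4 ends as a ketone, so its configuration is not critical. The β epimer is drawn.
- **Assumption.** The prolinamide catalyst should give the prenyl triketone the same sense of induction as its methyl and allyl analogues. The mirror-image catalyst would serve otherwise.

**Route**

Step 1
Reactants: 1 cyclohexane-1,3-dione; 2 prenyl bromide
Product: 3 2-prenylcyclohexane-1,3-dione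
Conditions: KOH (1 equiv), H2O, 0 °C → rt
Reagents that add atoms: none
Why: SN2 C-alkylation of the stabilised 1,3-dione enolate with a reactive allylic bromide in water, where solvation of the enolate oxygen favours attack through carbon; no stereocentre is formed.

Step 2
Reactants: 3 2-prenylcyclohexane-1,3-dione; 4 methyl vinyl ketone
Product: 6 (8aR)-8a-prenyl-4a(5)-octalene-1,6-dione, via triketone 5 (not isolated)
Conditions: Et3N (1 mol %), neat, rt; then N-tosyl-(Sa)-binam-L-prolinamide (5 mol %), PhCO2H (2.5 mol %), neat, rt
Reagents that add atoms: none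
Why: Robinson annulation run as a Michael addition followed by an enamine-mediated desymmetrising aldol condensation of the Hajos–Parrish–Eder–Sauer–Wiechert type, in which the L-prolinamide distinguishes the two enantiotopic ring ketones and sets C8a in the spatial sense of the (S)-methyl series (the descriptor reads R only because prenyl outranks C8 in the CIP order).

Step 3
Reactants: 6 (8aR)-8a-prenyl-4a(5)-octalene-1,6-dione
Product: 7 1β-hydroxy-8a-prenyl-4a(5)-octalen-6-one
Conditions: NaBH4 (0.3 equiv), EtOH, 0 °C
Reagents that add atoms: none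
Why: Chemoselective borohydride reduction of the isolated C1 ketone in the presence of the less electrophilic enone, as in the Wieland–Miescher ketone series; hydride enters axially on the α face, anti to the axial prenyl group, so the C1 hydroxyl becomes equatorial and β.

Step 4
Reactants: 7 1β-hydroxy-8a-prenyl-4a(5)-octalen-6-one
Product: 8 1β-TBSO linear TBS dienol ether (C4=C4a and C5=C6)
Conditions: TBSOTf (2.5 equiv), Et3N, CH2Cl2, 0 °C → rt
Reagents that add atoms: TBSOTf, CC(C)(C)[Si](C)(C)OS(=O)(=O)C(F)(F)F
Why: Soft enolisation with silyl triflate and amine under equilibrating conditions gives the linearly conjugated silyl dienol ether while the same reagent silylates the C1 alcohol, so two tasks are done at once and no stereocentre is touched.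

Step 5
Reactants: 8 1β-TBSO linear TBS dienol ether
Product: 9 1β-TBSO-4β-hydroxy-8a-prenyl-4a(5)-octalen-6-one
Conditions: m-CPBA (1.0 equiv), CH2Cl2, −20 °C; aq. NaHCO3/Na2S2O3 work-up
Reagents that add atoms: m-CPBA, OOC(=O)c1cccc(Cl)c1
Why: Vinylogous Rubottom oxidation, in which the peracid attacks the electron-rich terminal C4=C4a bond of the dienol ether far faster than the prenyl alkene and collapse of the epoxide returns the enone; oxygen should arrive axially on the β face, as in the 6β-hydroxylation of steroidal 3,5-dienol ethers.

Step 6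
Reactants: 9 1β-TBSO-4β-hydroxy-8a-prenyl-4a(5)-octalen-6-one
Product: 10 1β/4β-bis(TBSO)-8a-prenyl-4a(5)-octalen-6-one
Conditions: TBSOTf, 2,6-lutidine, CH2Cl2, −78 → 0 °C
Reagents that add atoms: TBSOTf, CC(C)(C)[Si](C)(C)OS(=O)(=O)C(F)(F)F
Why: Standard silylation of a hindered axial secondary alcohol with the reactive silyl triflate and a weak hindered base that does not enolise the enone; configuration is retained.

Step 7
Reactants: 10 1β/4β-bis(TBSO)-8a-prenyl-4a(5)-octalen-6-one
Product: 12 1β/4β-bis(TBSO) cross-conjugated 4a(5),7-dien-6-one, via TMS dienol ether 11 (not isolated)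
Conditions: LDA, THF, −78 °C, then TMSCl; crude, Pd(OAc)2 (1.1 equiv), MeCN, rt
Reagents that add atoms: none
Why: Saegusa–Ito dehydrogenation, in which kinetic deprotonation of the enone takes place at C7 (α′ position) and the derived oxa-π-allyl palladium species loses the C8 hydrogen by β-hydride elimination, so the new alkene can form only at C7=C8.

Step 8
Reactants: 13 2-bromo-1,4-dimethoxybenzene
Product: 15 2-bromo-3-iodo-1,4-dimethoxybenzene, via aryllithium 14 (not isolated)
Conditions: LDA, THF, −78 °C; I2, −78 °C
Reagents that add atoms: iodine, II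
Why: Directed ortho-lithiation at the most acidic CH, flanked by bromine and methoxy, followed by an iodine quench at low temperature before lithium bromide can be lost.

Step 9
Reactants: 12 1β/4β-bis(TBSO) cross-conjugated dienone; 15 2-bromo-3-iodo-1,4-dimethoxybenzene
Product: 18 8α-(2-bromo-3,6-dimethoxyphenyl) enone, via aryl Grignard reagent 16 (not isolated), via TMS dienol ether 17 (not isolated)
Conditions: 15, iPrMgCl·LiCl, THF, −40 °C; CuBr·SMe2 (30 mol %), TMSCl, DMPU, 12, −78 → −20 °C; 1 M HCl, THF, 0 °C
Reagents that add atoms: none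
Why: Selective iodine–magnesium exchange followed by copper-catalysed, TMSCl-accelerated conjugate addition to the less substituted enone arm; the aryl group enters C8 perpendicular to the flat dienone ring on the α face, anti to the neighbouring prenyl group (as in the 1α-alkylation of steroidal 1,4-dien-3-ones), which sets C8 with the aryl group axial and trans to prenyl.

Step 10
Reactants: 18 8α-(2-bromo-3,6-dimethoxyphenyl) enone
Product: 19 6α-hydroxy-6β-methyl tertiary allylic alcohol
Conditions: MeLi, CeCl3, THF, −78 °C
Reagents that add atoms: methyllithium, C[Li]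
Why: 1,2-Addition of a weakly basic organocerium reagent to the enone carbonyl; the axial 8α-aryl group is 1,3-related to C6 and shields the α face, so methyl arrives from the β face and the C6 oxygen is left α, cis to the aryl group.

Step 11
Reactants: 19 6α-hydroxy-6β-methyl tertiary allylic alcohol
Product: 22 6α-acetoxy pinacol boronate, via dilithio species 20 (not isolated), via lithium alkoxide boronate 21 (not isolated)
Conditions: n-BuLi (2.2 equiv), THF, −78 °C; iPrOBpin; Ac2O, −78 °C → rt
Reagents that add atoms: 2-isopropoxy-4,4,5,5-tetramethyl-1,3,2-dioxaborolane, CC(C)OB1OC(C)(C)C(C)(C)O1; acetic anhydride, CC(=O)OC(C)=O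
Why: Bromine–lithium exchange on the lithium alkoxide, borylation of the aryllithium and acylation of the remaining tertiary lithium alkoxide are three standard reactions run in sequence, so boron is in place before any ester exists and the hindered alcohol is acetylated in its most reactive form without change at any stereocentre.

Step 12
Reactants: 22 6α-acetoxy pinacol boronate
Product: 23 6α-acetoxy arylboronic acid (key precursor)
Conditions: NaIO4, NH4OAc, acetone/H2O, rt
Reagents that add atoms: water, O
Why: Periodate glycol cleavage removes the pinacol released in the hydrolysis equilibrium and so drives the ester to the free boronic acid at near-neutral pH, which should spare the tertiary allylic acetate, the silyl ethers and the alkenes.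

Step 13
Reactants: 23 6α-acetoxy arylboronic acid
Product: 24 tetracyclic 1β/4β-bis(TBSO) dimethyl ether (key product)
Conditions: Pd(OAc)2 (10 mol %), 1,10-phenanthroline (12 mol %), AgSbF6 (10 mol %), ClCH2CH2Cl (0.01 M), 60 °C
Reagents that add atoms: none
Why: Transmetalation of the boronic acid to the cationic, phenanthroline-bound divalent palladium acetate gives an aryl–palladium species held under ring C, where the carbonyl oxygen of the 6α-acetate can bind it; syn migratory insertion into C4a=C5 joins the arene carbon to C4a and puts palladium on C5, and syn β-acetoxy elimination gives the C5=C6 alkene and returns divalent palladium, so the cycle is redox-neutral. The closest known reaction type is the palladium-catalysed, γ-selective and syn-stereospecific allyl–aryl coupling of allylic acetates with arylboronic acids, which also builds quaternary benzylic carbons from γ,γ-disubstituted substrates; here both partners sit in one molecule. Ring B (C4a, C8a, C8 and two arene carbons) closes in the 5-exo-trig mode, whereas the 6-endo alternative at C5 would demand a boat-shaped ring C. The only new stereocentre, C4a, is controlled by the tether, because an axial 8α-aryl group can reach only the α face of C4a, while the prenyl alkene on the β face is out of reach. The step needs insertion to outrun ionisation of the tertiary acetate and protodeboronation, and it needs a clean termination: no zerovalent palladium is present to ionise the acetate, silver is kept equimolar with palladium, and the C5–palladium intermediate has no β-hydrogen (C4a and C6 are fully substituted), so the cis 6α-acetate set in step 10 is the only group that can leave.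

Step 14
Reactants: 24 tetracyclic 1β/4β-bis(TBSO) dimethyl ether
Product: 25 tetracyclic 1β/4β-diol
Conditions: TBAF, THF, 50 °C
Reagents that add atoms: none
Why: Fluoride-induced desilylation driven by the strength of the Si–F bond removes both ethers at once, and the non-acidic medium avoids acid-induced addition of the C1 hydroxyl to the prenyl alkene.

Step 15
Reactants: 25 tetracyclic 1β/4β-diol
Product: 26 tetracyclic 1,4-dione
Conditions: DMP, CH2Cl2, rt
Reagents that add atoms: none
Why: Dess–Martin oxidation converts both hindered secondary carbinols into ketones under mild conditions and erases the auxiliary stereocentres C1 and C4, while the quaternary neighbours C8a and C4a exclude epimerisation.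

Step 16
Reactants: 26 tetracyclic 1,4-dione
Product: 27 ene-dione dimethyl ether
Conditions: IBX, DMSO, 70 °C
Reagents that add atoms: none
Why: IBX dehydrogenation of ketones through their enols; both ketones can enolise only toward C2/C3 because C4a and C8a are quaternary, so only the C2=C3 ene-dione can form and no further enolisable position remains.

Step 17
Reactants: 27 ene-dione dimethyl ether
Product: 29 target hydroquinone, via quinone 28 (not isolated)
Conditions: (NH4)2Ce(NO3)6, MeCN/H2O, 0 °C; then aq. Na2S2O4, EtOAc, rt, brief
Reagents that add atoms: water, O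
Why: Oxidative demethylation of the hydroquinone dimethyl ether to the p-quinone (fast enough at 0 °C to spare the trisubstituted alkenes) followed by a short dithionite reduction, which should reduce the much more easily reduced quinone and leave the ene-dione; no stereocentre is involved.

**Compound list**

1 | cyclohexane-1,3-dione | O=C1CCCC(=O)C1 | starting material
2 | prenyl bromide (1-bromo-3-methylbut-2-ene) | CC(C)=CCBr | starting material
3 | 2-prenylcyclohexane-1,3-dione | CC(C)=CCC1C(=O)CCCC1=O | intermediate
4 | methyl vinyl ketone | CC(=O)C=C | starting material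
5 | 2-(3-oxobutyl)-2-prenylcyclohexane-1,3-dione | CC(C)=CCC1(CCC(C)=O)C(=O)CCCC1=O | intermediate
6 | (8aR)-8a-prenyl-4a(5)-octalene-1,6-dione (prenyl analogue of the Wieland–Miescher ketone) | CC(C)=CC[C@@]12C(=O)CCCC1=CC(=O)CC2 | intermediate
7 | 1β-hydroxy enone (OH equatorial, cis to prenyl) | CC(C)=CC[C@@]12[C@@H](O)CCCC1=CC(=O)CC2 | intermediate
8 | 1β-TBSO, C6 TBS dienol ether with C4=C4a and C5=C6 | CC(C)=CC[C@@]12[C@@H](O[Si](C)(C)C(C)(C)C)CCC=C1C=C(O[Si](C)(C)C(C)(C)C)CC2 | intermediate
9 | 1β-TBSO-4β-hydroxy enone (C4 OH axial, cis to prenyl) | CC(C)=CC[C@@]12[C@@H](O[Si](C)(C)C(C)(C)C)CC[C@@H](O)C1=CC(=O)CC2 | intermediate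
10 | 1β,4β-bis(TBSO) enone | CC(C)=CC[C@@]12[C@@H](O[Si](C)(C)C(C)(C)C)CC[C@@H](O[Si](C)(C)C(C)(C)C)C1=CC(=O)CC2 | intermediate
11 | cross-conjugated C6 TMS dienol ether (C4a=C5, C6=C7) | CC(C)=CC[C@@]12[C@@H](O[Si](C)(C)C(C)(C)C)CC[C@@H](O[Si](C)(C)C(C)(C)C)C1=CC(O[Si](C)(C)C)=CC2 | intermediate
12 | 1β,4β-bis(TBSO) 4a(5),7-dien-6-one | CC(C)=CC[C@@]12[C@@H](O[Si](C)(C)C(C)(C)C)CC[C@@H](O[Si](C)(C)C(C)(C)C)C1=CC(=O)C=C2 | intermediate
13 | 2-bromo-1,4-dimethoxybenzene | COc1ccc(OC)c(Br)c1 | starting material
14 | 2-bromo-3,6-dimethoxyphenyllithium | COc1ccc(OC)c([Li])c1Br | intermediate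
15 | 2-bromo-3-iodo-1,4-dimethoxybenzene | COc1ccc(OC)c(I)c1Br | intermediate
16 | 2-bromo-3,6-dimethoxyphenylmagnesium chloride | COc1ccc(OC)c([Mg]Cl)c1Br | intermediate
17 | 8α-aryl C6 TMS dienol ether (C4a=C5, C6=C7) | CC(C)=CC[C@@]12[C@@H](O[Si](C)(C)C(C)(C)C)CC[C@@H](O[Si](C)(C)C(C)(C)C)C1=CC(O[Si](C)(C)C)=C[C@@H]2c1c(Br)c(OC)ccc1OC | intermediate
18 | 8α-(2-bromo-3,6-dimethoxyphenyl) enone (aryl axial, trans to prenyl) | CC(C)=CC[C@@]12[C@@H](O[Si](C)(C)C(C)(C)C)CC[C@@H](O[Si](C)(C)C(C)(C)C)C1=CC(=O)C[C@@H]2c1c(Br)c(OC)ccc1OC | intermediate
19 | 6α-hydroxy-6β-methyl allylic alcohol (OH cis to aryl) | CC(C)=CC[C@@]12[C@@H](O[Si](C)(C)C(C)(C)C)CC[C@@H](O[Si](C)(C)C(C)(C)C)C1=C[C@](C)(O)C[C@@H]2c1c(Br)c(OC)ccc1OC | intermediate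
20 | dilithio species (C6 lithium alkoxide, ortho-aryllithium) | CC(C)=CC[C@@]12[C@@H](O[Si](C)(C)C(C)(C)C)CC[C@@H](O[Si](C)(C)C(C)(C)C)C1=C[C@](C)(O[Li])C[C@@H]2c1c([Li])c(OC)ccc1OC | intermediate
21 | C6 lithium alkoxide, ortho-pinacol boronate | CC(C)=CC[C@@]12[C@@H](O[Si](C)(C)C(C)(C)C)CC[C@@H](O[Si](C)(C)C(C)(C)C)C1=C[C@](C)(O[Li])C[C@@H]2c1c(B3OC(C)(C)C(C)(C)O3)c(OC)ccc1OC | intermediate
22 | 6α-acetate, ortho-pinacol boronate | CC(C)=CC[C@@]12[C@@H](O[Si](C)(C)C(C)(C)C)CC[C@@H](O[Si](C)(C)C(C)(C)C)C1=C[C@](C)(OC(C)=O)C[C@@H]2c1c(B3OC(C)(C)C(C)(C)O3)c(OC)ccc1OC | intermediate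
23 | key precursor: aryl octalin with C4a=C5 alkene, 6α-acetate, ortho-boronic acid, 1β,4β-bis(TBSO) | CC(C)=CC[C@@]12[C@@H](O[Si](C)(C)C(C)(C)C)CC[C@@H](O[Si](C)(C)C(C)(C)C)C1=C[C@](C)(OC(C)=O)C[C@@H]2c1c(B(O)O)c(OC)ccc1OC | intermediate
24 | key product: tetracycle with arene bridge α on C8 and C4a, C5=C6 alkene, 1β,4β-bis(TBSO) | CC(C)=CC[C@@]12[C@@H](O[Si](C)(C)C(C)(C)C)CC[C@@H](O[Si](C)(C)C(C)(C)C)[C@@]13C=C(C)C[C@@H]2c1c(OC)ccc(OC)c13 | intermediate
25 | tetracyclic 1β,4β-diol | CC(C)=CC[C@@]12[C@@H](O)CC[C@@H](O)[C@@]13C=C(C)C[C@@H]2c1c(OC)ccc(OC)c13 | intermediate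
26 | tetracyclic 1,4-dione | CC(C)=CC[C@@]12C(=O)CCC(=O)[C@@]13C=C(C)C[C@@H]2c1c(OC)ccc(OC)c13 | intermediate
27 | tetracyclic 2-ene-1,4-dione, hydroquinone dimethyl ether | CC(C)=CC[C@@]12C(=O)C=CC(=O)[C@@]13C=C(C)C[C@@H]2c1c(OC)ccc(OC)c13 | intermediate
28 | tetracyclic 2-ene-1,4-dione p-quinone | CC(C)=CC[C@@]12C(=O)C=CC(=O)[C@@]13C=C(C)C[C@@H]2C4=C3C(=O)C=CC4=O | intermediate
29 | CNP0513322.1, (4aR,8R,8aS) in the numbering used here | CC(C)=CC[C@@]12C(=O)C=CC(=O)[C@@]13C=C(C)C[C@@H]2c1c(O)ccc(O)c13 | target

**Step count**

Total step count: 17.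
Longest linear sequence: 16 (steps 1–7 and 9–17). Step 8 is a one-step side branch.

**Steps most likely to fail**

**Step 13.**
- What may go wrong:
  - ionisation of the tertiary allylic acetate by the cationic metal salts followed by elimination;
  - protodeboronation of the hindered, electron-rich boronic acid;
  - slow rotation of the aryl group into the rotamer that places the metal under ring C;
  - refusal of the aryl–palladium species to insert at fully substituted C4a beside quaternary C8a.
- Fallback (sets out from 19, comes back at 24): the same bond is made with stoichiometric copper and a leaving group that carries the metal. Alcohol 19 is deprotonated with n-BuLi and treated with PhNCO to give N-phenylcarbamate F1. N-deprotonation (n-BuLi), bromine–lithium exchange (t-BuLi, −78 °C) and addition of CuI·2LiCl give chelated lithium aryl(amido)cuprate F2. In this species copper is tied both to the arene carbon and to the carbamate nitrogen on the α face. On warming, a carbamate-directed syn SN2′ displacement should pass the aryl group to C4a and expel the carbamate from C6, giving 24.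

**Step 9.**
- What may go wrong: slow transfer of the doubly ortho-substituted aryl group from copper to C8, which lies next to quaternary C8a. In that case 1,2-addition, or aryne formation by loss of magnesium halide, could take over.
- Fallback (sets out from 12 and 13, comes back at 20): the arene is brought in without the ortho handle and is metalated afterwards. Bromide 13 and Mg give 2,5-dimethoxyphenylmagnesium bromide F3. Under the copper/TMSCl regime of step 9 this adds to 12 to give TMS dienol ether F4 and, after the acid work-up, 8α-(2,5-dimethoxyphenyl) enone F5. MeLi/CeCl3 as in step 10 gives tertiary alcohol F6. n-BuLi/TMEDA (Et2O, 0 °C) then removes the hydroxyl proton and lithiates the arene CH that lies between the C8-bearing and the methoxy-bearing carbons. This is a directed ortho-metalation in which the neighbouring methoxy group and the syn-axial 6α-alkoxide should cooperate. The product is dilithio species 20, which is carried on as in step 11.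

**Step 5.**
- What may go wrong: competing epoxidation of the prenyl double bond, or oxygen transfer to C5 instead of C4.
- Fallback (sets out from 1, comes back at 9): the nucleophilic side-chain alkene is kept masked as a terminal allyl group until the peracid step is over.
  - Allyl bromide/KOH converts 1 into 2-allylcyclohexane-1,3-dione F7.
  - The conditions of step 2 give allyl triketone F8 and then allyl enedione F9.
  - The conditions of steps 3–5 give allyl hydroxy enone F10, allyl bis-silyl dienol ether F11 and allyl γ-hydroxy enone F12.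
  - Cross-metathesis of F12 with 2-methylbut-2-ene (second-generation Grubbs catalyst, CH2Cl2, 40 °C) turns allyl into prenyl and gives 9.

Further compounds
F1 | step 13 | 6α-(N-phenylcarbamoyloxy) aryl bromide | CC(C)=CC[C@@]12[C@@H](O[Si](C)(C)C(C)(C)C)CC[C@@H](O[Si](C)(C)C(C)(C)C)C1=C[C@](C)(OC(=O)Nc1ccccc1)C[C@@H]2c1c(Br)c(OC)ccc1OC
F2 | step 13 | chelated lithium aryl(amido)cuprate | CC(C)=CC[C@@]12[C@@H](O[Si](C)(C)C(C)(C)C)CC[C@@H](O[Si](C)(C)C(C)(C)C)C1=C[C@](C)(OC(=O)N(c3ccccc3)[Cu-]4)C[C@@H]2c1c4c(OC)ccc1OC.[Li+]
F3 | step 9 | 2,5-dimethoxyphenylmagnesium bromide | COc1ccc(OC)c([Mg]Br)c1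
F4 | step 9 | 8α-(2,5-dimethoxyphenyl) C6 TMS dienol ether | CC(C)=CC[C@@]12[C@@H](O[Si](C)(C)C(C)(C)C)CC[C@@H](O[Si](C)(C)C(C)(C)C)C1=CC(O[Si](C)(C)C)=C[C@@H]2c1cc(OC)ccc1OC
F5 | step 9 | 8α-(2,5-dimethoxyphenyl) enone | CC(C)=CC[C@@]12[C@@H](O[Si](C)(C)C(C)(C)C)CC[C@@H](O[Si](C)(C)C(C)(C)C)C1=CC(=O)C[C@@H]2c1cc(OC)ccc1OC
F6 | step 9 | 8α-(2,5-dimethoxyphenyl) 6α-hydroxy-6β-methyl alcohol | CC(C)=CC[C@@]12[C@@H](O[Si](C)(C)C(C)(C)C)CC[C@@H](O[Si](C)(C)C(C)(C)C)C1=C[C@](C)(O)C[C@@H]2c1cc(OC)ccc1OC
F7 | step 5 | 2-allylcyclohexane-1,3-dione | C=CCC1C(=O)CCCC1=O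
F8 | step 5 | 2-allyl-2-(3-oxobutyl)cyclohexane-1,3-dione | C=CCC1(CCC(C)=O)C(=O)CCCC1=O
F9 | step 5 | 8a-allyl-4a(5)-octalene-1,6-dione (same spatial sense as 6) | C=CC[C@@]12C(=O)CCCC1=CC(=O)CC2
F10 | step 5 | 8a-allyl 1β-hydroxy enone | C=CC[C@@]12[C@@H](O)CCCC1=CC(=O)CC2
F11 | step 5 | 8a-allyl 1β-TBSO linear TBS dienol ether | C=CC[C@@]12[C@@H](O[Si](C)(C)C(C)(C)C)CCC=C1C=C(O[Si](C)(C)C(C)(C)C)CC2
F12 | step 5 | 8a-allyl 1β-TBSO-4β-hydroxy enone | C=CC[C@@]12[C@@H](O[Si](C)(C)C(C)(C)C)CC[C@@H](O)C1=CC(=O)CC2
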